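(The readings are calculated on assumed constants; scatter was added.)

The readings stop at 31 min, so the end of the eta run, which repeats the alpha charge, cannot be read from any of them; we have to reach it through rates.

| flask | substrate | free catalyst | time |
|---|---|---|---|
| alpha | 300 mM | 9.00 mM |  |
| beta | 300 mM | 13.0 mM |  |
| zeta | 450 mM | 9.00 mM |  |
| eta | 300 mM | 9.00 mM | 78 min |

| alpha run: time / min | alpha run: [product] / mM | beta run: time / min | beta run: [product] / mM | zeta run: time / min | zeta run: [product] / mM |
|---|---|---|---|---|---|
| 3.9 | 21.2 | 3.9 | 48.8 | 3.9 | 8.9 |
| 7.8 | 46.3 | 7.8 | 113.5 | 7.8 | 22.2 |
| 12 | 74.4 | 12 | 183.1 | 12 | 33.4 |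
| 16 | 101.6 | 16 | 235.4 | 16 | 48.5 |
| 19 | 124.8 | 19 | 265.3 | 19 | 59.5 |
| 23 | 151.8 | 23 | 282.6 | 23 | 70.6 |
| 27 | 181.8 | 27 | 288.7 | 27 | 87.9 |
| 31 | 209.1 | 31 | 292.6 | 31 | 103.5 |

(readings scatter by 2 mM)

- Overall: substrate -> product, with free catalyst as catalyst.
- Constant volume, constant temperature.
- Bound and free are read together.
- An order is taken over about fifteen percent of the charge, up and down.

* order of the initial rate in [substrate], near the charge of the alpha run, the rate being that where two percent of its substrate are product (one fixed amount of product, the same in the runs compared)
* order of the initial rate in [free catalyst], near the charge of the alpha run, the rate being that where two percent of its substrate are product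
* product in the eta run at 78 min, as a share of the substrate charged

Between its first two readings the alpha run gains 6.44 mM min⁻¹, while the zeta run, charged with more substrate, gains 3.41 mM min⁻¹. Extra substrate therefore gives a slower rate, by the factor 0.530, and we read an order in substrate of −1.57 over that wide step.

More free catalyst acts the other way, and here we compare times. The alpha run shows 74.4 mM of product at 12 min; the beta run, interpolated between its first two readings, gets there at 5.44 min. We call the time the alpha run needs for an amount of product, divided by the time the beta run needs for the same amount, the clock factor:

clock factor = 2.20

Our order in free catalyst, read over the step from the alpha run to the beta run, is then 2.15.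

The two runs share a substrate charge, so if the clock factor held to the end, the eta run at 78 min would stand where the beta run stands at 35.4 min, a little past its last reading. There we need only the small remainder. The beta run's substrate not yet turned falls from 17.4 mM to 7.40 mM over its last readings, which gives a tail constant, read with the scatter, of:

tail constant = 0.107 min⁻¹

not yet turned at the asked time = 4.63 mM

share made = 98.5 %

The forecast gives −1.6 for the order in substrate, 2.4 for the order in free catalyst and 96 % for the share made, expecting that alpha will “then tail off as beta does”.

The flask gives −1.4, 2.1 and 95.3 %, against our −1.57, 2.15 and 98.5 %; our end share stands 3.2 percentage points too high.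

    free catalyst + substrate ⇌ catalyst-substrate complex, settled at all times (3.730 M⁻¹)
    catalyst-substrate complex + free catalyst → product + 2 free catalyst (930.0 M⁻¹ min⁻¹)
    2 free catalyst → 2 spent catalyst (3.642 M⁻¹ min⁻¹)
    catalyst-substrate complex + substrate ⇌ doubly bound catalyst, settled at all times (5.590 M⁻¹)

Dividing the alpha run's time to half turned, 22.7 min, by the clock factor gives 10.3 min for the beta run, whose time is 10.2 min. The negative order in substrate near the alpha charge is due to the association of catalyst-substrate complex with substrate to doubly bound catalyst, which is substrate inhibition. Without that step the order in substrate near the alpha charge is −0.029, against −1.4 as it is.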